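The isoindolinone is cut at its nitrogen. N2, the atom that holds the CH2CH2OH chain, is bonded on one side to the carbonyl carbon C3 and on the other to the spiro carbon C1, which is also C2' of the naphtho[1,8-bc]furan and carries the furan oxygen. Such a C(=O)–N(CH2CH2OH)–C(quaternary) array is what insertion of 2-azidoethanol into a benzo-fused cyclobutanone leaves: one operation forms both C–N bonds, widens the four-membered ketone ring to the lactam and brings in the side chain, with the spiro carbon migrating with retention. The precursor is the enantiopure spiro[benzocyclobutenone–naphthofuran] ketone, naphthol masked as a triisopropylsilyl ether, assembled by classical reactions and resolved before the four-membered ring is closed.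

Key step: step 10

Assumption: 1-[4-(benzyloxy)phenyl]propan-2-one (1) is taken as a catalogue chemical; it is otherwise one O-benzylation away from 4-hydroxyphenylacetone.

Remark: the spiro carbon has the same spatial arrangement in 13, 16, 20 and 21; its descriptor reads R in 13 and 21 and S in 16 and 20 only because the CIP ranking of the two aryl groups changes when bromine is lost and when the silyl group is removed.

Step 1
Reactants: 1 1-[4-(benzyloxy)phenyl]propan-2-one
Product: 3 4-[4-(benzyloxy)phenyl]-3-methylbut-2-enoic acid (E/Z; the but-3-enoic isomer may accompany it), via ethyl ester 2 (not isolated)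
Conditions: (EtO)2P(O)CH2CO2Et, NaH, THF, 0 °C to rt; then NaOH, EtOH/H2O, 70 °C; HCl to pH 2
Reagents that add atoms: triethyl phosphonoacetate CCOC(=O)CP(=O)(OCC)OCC; sodium hydroxide [Na+].[OH-]
Why: Horner–Wadsworth–Emmons olefination of the benzyl methyl ketone and saponification of the crude ester should give the acid, whose double-bond position and geometry do not matter because they equilibrate under the conditions of step 2.

Step 2
Reactants: 3 4-[4-(benzyloxy)phenyl]-3-methylbut-2-enoic acid
Product: 4 7-(benzyloxy)-3-methylnaphthalen-1-yl acetate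
Conditions: Ac2O, NaOAc, 140 °C
Reagents that add atoms: acetic anhydride CC(=O)OC(C)=O
Why: The ring-closing step of the Stobbe naphthol synthesis (mixed anhydride, dienyl ketene, 6π-electrocyclisation onto either of the two equivalent ortho carbons, tautomerisation, acetylation) should build the naphthalene with the future furan oxygen at C1 as acetate, already distinguished from the future phenol oxygen at C7 as benzyl ether.

Step 3
Reactants: 4 7-(benzyloxy)-3-methylnaphthalen-1-yl acetate
Product: 5 7-hydroxy-3-methylnaphthalen-1-yl acetate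
Conditions: H2 (1 atm), Pd/C, EtOAc, rt
Reagents that add atoms: none
Why: Catalytic hydrogenolysis of the benzyl aryl ether should free the C7 hydroxyl and leave the aryl acetate untouched.

Step 4
Reactants: 5 7-hydroxy-3-methylnaphthalen-1-yl acetate
Product: 6 7-methyl-1,2-dioxo-1,2-dihydronaphtho[2,1-b]furan-9-yl acetate
Conditions: (COCl)2, Et2O, 0 °C to reflux; then AlCl3, CH2Cl2, 0 °C
Reagents that add atoms: oxalyl chloride ClC(=O)C(=O)Cl
Why: Stollé-type annulation, O-acylation by oxalyl chloride followed by intramolecular Friedel–Crafts acylation at the neighbouring alpha carbon C8 (the position that reacts in 2-naphthol itself), should give the flat keto lactone with the acetoxy group peri to the ketone.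

Step 5
Reactants: 7 3-bromoanisole; 6 7-methyl-1,2-dioxo-1,2-dihydronaphtho[2,1-b]furan-9-yl acetate
Product: 9 rac-1-(2-bromo-6-methoxyphenyl)-1-hydroxy-7-methyl-2-oxo-1,2-dihydronaphtho[2,1-b]furan-9-yl acetate, via 2-bromo-6-methoxyphenyllithium 8 (not isolated)
Conditions: 7 (1.2 equiv), LiN(i-Pr)2, THF, −78 °C; then 6 in THF, −78 °C; AcOH, −78 °C
Reagents that add atoms: none
Why: Directed ortho-lithiation of 3-bromoanisole between bromine and methoxy and 1,2-addition of the aryllithium to the ketone carbonyl of the 1,2-dione, the more electrophilic and sterically open carbonyl group, should give the crowded tertiary carbinol as a racemate.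

Step 6
Reactants: 9 rac-1-(2-bromo-6-methoxyphenyl)-1-hydroxy-7-methyl-2-oxo-1,2-dihydronaphtho[2,1-b]furan-9-yl acetate
Product: 11 rac-2-(2-bromo-6-methoxyphenyl)-3-hydroxy-N-methoxy-N,7-dimethyl-2H-naphtho[1,8-bc]furan-2-carboxamide, via trihydroxy Weinreb amide 10 (not isolated)
Conditions: MeNH(OMe)·HCl (4 equiv), i-PrMgCl (9 equiv), THF, −20 °C to rt; 1 M HCl work-up; then TsOH·H2O (cat.), CH2Cl2, rt
Reagents that add atoms: N,O-dimethylhydroxylamine hydrochloride CNOC.Cl
Why: Weinreb aminolysis by the magnesium amide should open the aryl lactone and remove the acetate, and the 8-hydroxy-1-naphthyl carbinol so formed should undergo the classical acid-catalysed cyclodehydration to the 2H-naphtho[1,8-bc]furan (ionisation to the quinone-methide-type cation and capture by the peri hydroxyl), which creates the spiro stereocentre as a racemate.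

Step 7
Reactants: 11 rac-2-(2-bromo-6-methoxyphenyl)-3-hydroxy-N-methoxy-N,7-dimethyl-2H-naphtho[1,8-bc]furan-2-carboxamide
Product: 12 rac-2-(2-bromo-6-methoxyphenyl)-N-methoxy-N,7-dimethyl-3-[(triisopropylsilyl)oxy]-2H-naphtho[1,8-bc]furan-2-carboxamide
Conditions: i-Pr3SiOTf, 2,6-lutidine, CH2Cl2, 0 °C
Reagents that add atoms: triisopropylsilyl trifluoromethanesulfonate CC(C)[Si](OS(=O)(=O)C(F)(F)F)(C(C)C)C(C)C
Why: Silylation of the hindered naphthol with the silyl triflate should give the silyl ether, which prevents phenoxide formation and oxygen-assisted opening of the spiro ether in the organolithium and Lewis acid steps.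

Step 8
Reactants: 12 rac-2-(2-bromo-6-methoxyphenyl)-N-methoxy-N,7-dimethyl-3-[(triisopropylsilyl)oxy]-2H-naphtho[1,8-bc]furan-2-carboxamide
Product: 13 (R)-2-(2-bromo-6-methoxyphenyl)-N-methoxy-N,7-dimethyl-3-[(triisopropylsilyl)oxy]-2H-naphtho[1,8-bc]furan-2-carboxamide
Conditions: preparative SFC, immobilised amylose tris(3,5-dimethylphenylcarbamate) phase, CO2/i-PrOH
Reagents that add atoms: none
Why: Resolution by chromatography on a chiral stationary phase should deliver the (R)-enantiomer of this neutral, configurationally stable amide (assignable by anomalous X-ray dispersion at bromine); this is where the absolute configuration of the single stereocentre is fixed.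

Step 9
Reactants: 13 (R)-2-(2-bromo-6-methoxyphenyl)-N-methoxy-N,7-dimethyl-3-[(triisopropylsilyl)oxy]-2H-naphtho[1,8-bc]furan-2-carboxamide
Product: 16 (S)-5-methoxy-7'-methyl-3'-[(triisopropylsilyl)oxy]spiro[bicyclo[4.2.0]octa-1,3,5-triene-7,2'-naphtho[1,8-bc]furan]-8-one, via aryllithium 14 (not isolated), via lithium hemiaminal 15 (not isolated)
Conditions: t-BuLi (2.1 equiv), THF, −78 to −20 °C; AcOH, −78 °C
Reagents that add atoms: none
Why: Parham cyclisation, bromine–lithium exchange followed by 4-exo-trig attack of the aryllithium on the Weinreb amide, should give a chelated tetrahedral adduct that releases the benzocyclobutenone only on quench (a known way to benzocyclobutenones from 2-bromoarylacetic Weinreb amides), and the fully substituted alpha carbon cannot epimerise.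

Step 10
Reactants: 16 (S)-5-methoxy-7'-methyl-3'-[(triisopropylsilyl)oxy]spiro[bicyclo[4.2.0]octa-1,3,5-triene-7,2'-naphtho[1,8-bc]furan]-8-one; 17 2-azidoethanol
Product: 20 (S)-2-(2-hydroxyethyl)-7-methoxy-7'-methyl-3'-[(triisopropylsilyl)oxy]spiro[isoindoline-1,2'-naphtho[1,8-bc]furan]-3-one, via spiro-oxazolidine aminodiazonium ion 18 (not isolated), via iminium ether 19 (not isolated)
Conditions: 17 (2 equiv, as CH2Cl2 solution), BF3·OEt2 (3 equiv), CH2Cl2, −78 °C to rt; concentrate; then sat. aq. NaHCO3, rt
Reagents that add atoms: water O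
Why: Proposed new method: BF3 promotes addition of the azido alcohol to the strained carbonyl group, the hemiketal ionises to an oxocarbenium ion and the azide nitrogen closes the spiro oxazolidine aminodiazonium ion 18 (5-endo-trig, the usual entry of hydroxyalkyl azides), after which the C–C bond antiperiplanar to the leaving N2 shifts to nitrogen and the iminium ether 19 is opened at its iminium carbon by aqueous NaHCO3. The closest known reaction is the BF3-mediated Schmidt insertion of 2-azidoethanol into cyclohexanones and other unstrained cyclic ketones, which gives N-(2-hydroxyethyl) lactams; a benzocyclobutenone has not been used, but relief of ring strain on rehybridisation and on expansion should help both the addition and the shift. The lactam ring is closed by this four-to-five ring expansion (a 1,2-shift from carbon to nitrogen), not by a cyclisation. No stereocentre is created: the migrating spiro carbon keeps its three other ligands and moves suprafacially with retention, so the configuration fixed in step 8 is carried into the N,O-ketal. The selectivity needed is migration of the spiro carbon and not of the aryl carbon; the spiro carbon is fully substituted and carries an oxygen lone-pair donor, the diazonium group should prefer the nitrogen invertomer that points away from this crowded centre and is then antiperiplanar to it, and an aryl shift inside the benzo-fused four-membered ring is geometrically poor. Ionisation of the spiro ether by the Lewis acid is not expected, because the cation would sit next to the carbonyl group in 16 and next to a positively charged nitrogen in 19, and the silyl ether removes the phenol that could assist it.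

Step 11
Reactants: 20 (S)-2-(2-hydroxyethyl)-7-methoxy-7'-methyl-3'-[(triisopropylsilyl)oxy]spiro[isoindoline-1,2'-naphtho[1,8-bc]furan]-3-one
Product: 21 (R)-3'-hydroxy-2-(2-hydroxyethyl)-7-methoxy-7'-methylspiro[isoindoline-1,2'-naphtho[1,8-bc]furan]-3-one (CNP0434366.1)
Conditions: Bu4NF, AcOH (1:1), THF, 0 °C
Reagents that add atoms: none
Why: Fluoride cleavage of the aryl silyl ether, buffered with acetic acid so that no free naphthoxide sits next to the spiro N,O-ketal, should give the target without touching the stereocentre.

Compound list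
1 | 1-[4-(benzyloxy)phenyl]propan-2-one | CC(=O)Cc1ccc(OCc2ccccc2)cc1 | starting material
2 | ethyl 4-[4-(benzyloxy)phenyl]-3-methylbut-2-enoate (E/Z) | CCOC(=O)C=C(C)Cc1ccc(OCc2ccccc2)cc1 | intermediate
3 | 4-[4-(benzyloxy)phenyl]-3-methylbut-2-enoic acid (E/Z) | OC(=O)C=C(C)Cc1ccc(OCc2ccccc2)cc1 | intermediate
4 | 7-(benzyloxy)-3-methylnaphthalen-1-yl acetate | CC(=O)Oc1cc(C)cc2ccc(OCc3ccccc3)cc12 | intermediate
5 | 7-hydroxy-3-methylnaphthalen-1-yl acetate | CC(=O)Oc1cc(C)cc2ccc(O)cc12 | intermediate
6 | 7-methyl-1,2-dioxo-1,2-dihydronaphtho[2,1-b]furan-9-yl acetate | CC(=O)Oc1cc(C)cc2ccc3OC(=O)C(=O)c3c12 | intermediate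
7 | 3-bromoanisole | COc1cccc(Br)c1 | starting material
8 | 2-bromo-6-methoxyphenyllithium | [Li]c1c(Br)cccc1OC | intermediate
9 | rac-1-(2-bromo-6-methoxyphenyl)-1-hydroxy-7-methyl-2-oxo-1,2-dihydronaphtho[2,1-b]furan-9-yl acetate | CC(=O)Oc1cc(C)cc2ccc3OC(=O)C(O)(c4c(Br)cccc4OC)c3c12 | intermediate
10 | rac-2-(2-bromo-6-methoxyphenyl)-2-(2,8-dihydroxy-6-methylnaphthalen-1-yl)-2-hydroxy-N-methoxy-N-methylacetamide | CON(C)C(=O)C(O)(c1c(Br)cccc1OC)c1c(O)ccc2cc(C)cc(O)c12 | intermediate
11 | rac-2-(2-bromo-6-methoxyphenyl)-3-hydroxy-N-methoxy-N,7-dimethyl-2H-naphtho[1,8-bc]furan-2-carboxamide | COc1cccc(Br)c1C1(Oc2cc(C)cc3ccc(O)c1c23)C(=O)N(C)OC | intermediate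
12 | rac-2-(2-bromo-6-methoxyphenyl)-N-methoxy-N,7-dimethyl-3-[(triisopropylsilyl)oxy]-2H-naphtho[1,8-bc]furan-2-carboxamide | COc1cccc(Br)c1C1(Oc2cc(C)cc3ccc(O[Si](C(C)C)(C(C)C)C(C)C)c1c23)C(=O)N(C)OC | intermediate
13 | (R)-2-(2-bromo-6-methoxyphenyl)-N-methoxy-N,7-dimethyl-3-[(triisopropylsilyl)oxy]-2H-naphtho[1,8-bc]furan-2-carboxamide | COc1cccc(Br)c1[C@@]1(Oc2cc(C)cc3ccc(O[Si](C(C)C)(C(C)C)C(C)C)c1c23)C(=O)N(C)OC | intermediate
14 | aryllithium from 13 (lithium in place of bromine, same configuration) | COc1cccc([Li])c1[C@@]1(Oc2cc(C)cc3ccc(O[Si](C(C)C)(C(C)C)C(C)C)c1c23)C(=O)N(C)OC | intermediate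
15 | lithium alkoxide of the N-methoxy-N-methyl hemiaminal of 16 (tetrahedral adduct) | COc1cccc2c1[C@@]1(Oc3cc(C)cc4ccc(O[Si](C(C)C)(C(C)C)C(C)C)c1c34)C2(O[Li])N(C)OC | intermediate
16 | (S)-5-methoxy-7'-methyl-3'-[(triisopropylsilyl)oxy]spiro[bicyclo[4.2.0]octa-1,3,5-triene-7,2'-naphtho[1,8-bc]furan]-8-one | COc1cccc2c1[C@@]1(Oc3cc(C)cc4ccc(O[Si](C(C)C)(C(C)C)C(C)C)c1c34)C2=O | intermediate
17 | 2-azidoethanol | OCCN=[N+]=[N-] | starting material
18 | spiro oxazolidine aminodiazonium ion at the former carbonyl carbon of 16, hydroxytrifluoroborate salt | COc1cccc2c1[C@@]1(Oc3cc(C)cc4ccc(O[Si](C(C)C)(C(C)C)C(C)C)c1c34)C21OCCN1[N+]#N.O[B-](F)(F)F | intermediate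
19 | ring-expanded iminium ether (oxazolinium fused to the isoindole ring), hydroxytrifluoroborate salt | COc1cccc2c1[C@@]1(Oc3cc(C)cc4ccc(O[Si](C(C)C)(C(C)C)C(C)C)c1c34)[N+]1=C2OCC1.O[B-](F)(F)F | intermediate
20 | (S)-2-(2-hydroxyethyl)-7-methoxy-7'-methyl-3'-[(triisopropylsilyl)oxy]spiro[isoindoline-1,2'-naphtho[1,8-bc]furan]-3-one | COc1cccc2c1[C@@]1(Oc3cc(C)cc4ccc(O[Si](C(C)C)(C(C)C)C(C)C)c1c34)N(CCO)C2=O | intermediate
21 | (R)-3'-hydroxy-2-(2-hydroxyethyl)-7-methoxy-7'-methylspiro[isoindoline-1,2'-naphtho[1,8-bc]furan]-3-one | COc1cccc2c1[C@@]1(Oc3cc(C)cc4ccc(O)c1c34)N(CCO)C2=O | target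

Total step count: 11. Longest linear sequence: 11 steps (1 to 21); 3-bromoanisole and 2-azidoethanol enter as purchased reagents.

Steps most likely to fail

First, step 10, which carries the label. The azido alcohol may fail to add to the crowded carbonyl group, the aryl carbon may migrate in place of the spiro carbon, or the Lewis acid may open the four-membered ring before nitrogen is inserted. The fallback uses known chemistry and sets out from 16. Condensation with O-(mesitylsulfonyl)hydroxylamine (CH2Cl2, 0 °C) gives the oxime O-mesitylsulfonate F1, whose sulfonate should sit on the flat aryl side and therefore anti to the spiro carbon. Beckmann ring expansion on basic Al2O3 in MeOH, the established conversion of cyclobutanones into γ-lactams with retention at the migrating carbon, gives the N-unsubstituted lactam F2. Deprotonation with KN(SiMe3)2 at −78 °C and immediate alkylation with 2-[(tert-butyldimethylsilyl)oxy]ethyl trifluoromethanesulfonate, kept cold so that alkylation outruns base-induced opening of the N,O-ketal, gives the N-(2-silyloxyethyl) lactam F3. Bu4NF/AcOH then removes both silyl groups and the sequence comes back to the route at 21.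

Second, step 4. Ring closure may take place at the other ortho carbon (C6), the peri acetyl group may migrate or be lost under the Lewis acid, or acylation next to the peri substituent may be sluggish. The fallback sets out from 5 and 7. Compound 7 is lithiated as in step 5 (8) and quenched with dimethyl oxalate to give methyl 2-(2-bromo-6-methoxyphenyl)-2-oxoacetate F4. Compound 5 is converted with EtMgBr (CH2Cl2/toluene, 0 °C) into its bromomagnesium naphthoxide F5, which binds F4 and delivers it to the ortho alpha carbon in a chelate-controlled, ortho-specific Friedel–Crafts hydroxyalkylation of a metal phenoxide with an α-keto ester. Lactonisation with loss of methanol gives 9, where the route is rejoined, and neither an acid chloride nor AlCl3 meets the acetate.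

Third, step 9. Closure of the strained ring may be slower than proton capture or intermolecular attack of the organolithium on the amide, or the aryl rotamer may hold the C–Li bond away from the amide. The fallback sets out from 13. Reduction with i-Bu2AlH (THF, −78 °C) gives the aldehyde F6. Palladium-catalysed intramolecular acylation of the aryl bromide by the aldehyde C–H bond (Pd2(dba)3, rac-BINAP, Cs2CO3, dioxane, 110 °C), a known route from α-quaternary (2-bromoaryl)acetaldehydes to benzocyclobutenones, then gives 16, where the route is rejoined.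

Further compounds
F1 | step 10 | O-mesitylsulfonyl oxime of 16 | COc1cccc2c1[C@@]1(Oc3cc(C)cc4ccc(O[Si](C(C)C)(C(C)C)C(C)C)c1c34)C2=NOS(=O)(=O)c1c(C)cc(C)cc1C
F2 | step 10 | (S)-7-methoxy-7'-methyl-3'-[(triisopropylsilyl)oxy]spiro[isoindoline-1,2'-naphtho[1,8-bc]furan]-3-one | COc1cccc2c1[C@@]1(Oc3cc(C)cc4ccc(O[Si](C(C)C)(C(C)C)C(C)C)c1c34)NC2=O
F3 | step 10 | (S)-2-[2-(tert-butyldimethylsilyloxy)ethyl]-7-methoxy-7'-methyl-3'-[(triisopropylsilyl)oxy]spiro[isoindoline-1,2'-naphtho[1,8-bc]furan]-3-one | COc1cccc2c1[C@@]1(Oc3cc(C)cc4ccc(O[Si](C(C)C)(C(C)C)C(C)C)c1c34)N(CCO[Si](C)(C)C(C)(C)C)C2=O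
F4 | step 4 | methyl 2-(2-bromo-6-methoxyphenyl)-2-oxoacetate | COC(=O)C(=O)c1c(Br)cccc1OC
F5 | step 4 | bromomagnesium 8-acetoxy-6-methylnaphthalen-2-olate | CC(=O)Oc1cc(C)cc2ccc(O[Mg]Br)cc12
F6 | step 9 | (R)-2-(2-bromo-6-methoxyphenyl)-7-methyl-3-[(triisopropylsilyl)oxy]-2H-naphtho[1,8-bc]furan-2-carbaldehyde | COc1cccc(Br)c1[C@@]1(Oc2cc(C)cc3ccc(O[Si](C(C)C)(C(C)C)C(C)C)c1c23)C=O
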